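Count working minutes before trusting any end value.

| flask | substrate | partner | time |
|---|---|---|---|
| east | 0.400 M | 0.480 M |  |
| north | 0.200 M | 0.280 M |  |
| south | 0.800 M | 0.480 M |  |
| north-east | 0.400 M | 1.20 M | 10 min |

| east run: time / min | east run: [target] / M | north run: time / min | north run: [target] / M | south run: time / min | south run: [target] / M |
|---|---|---|---|---|---|
| 0.40 | 0.0078 | 0.40 | 0.0029 | 0.40 | 0.0147 |
| 0.76 | 0.0145 | 0.76 | 0.0044 | 0.76 | 0.0259 |
| 1.4 | 0.0273 | 1.4 | 0.0091 | 1.4 | 0.0473 |
| 2.8 | 0.0429 | 2.8 | 0.0138 | 2.8 | 0.0796 |
| 5.3 | 0.0617 | 5.3 | 0.0220 | 5.3 | 0.1093 |
| 10 | 0.0776 | 10 | 0.0273 | 10 | 0.1304 |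

(standard deviation of a reading: 0.001 M)

- the exponent of [partner] in the starting rate at the charge of the east run (at the point where two percent of the substrate have become target)
- the exponent of [substrate] in the starting rate at the charge of the east run (at the point where two percent of the substrate have become target) (one fixed amount of target, the same in the runs compared)
- target in the north-east run at 10 min, as a share of the substrate charged

- Overall: substrate + partner -> target.
- Constant volume, constant temperature.
- "The second partner" is partner.
- An order is taken over about fifteen percent of the charge, up and down.

The east run is the simulated neighbour of the north-east run: it has the same substrate charge and less partner. I read its early rate at 0.76 min and divide its last reading by that rate: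

early rate = 0.0145 M / 0.76 min = 0.0191 M min⁻¹

east: 0.0776 M / 0.0191 M min⁻¹ = 4.07 min

I call this the working minutes: target at the last reading over early rate, or how long the run would need at its first speed to make what it made.

The south run gets the same count:

early rate = 0.0259 M / 0.76 min = 0.0341 M min⁻¹

south: 0.1304 M / 0.0341 M min⁻¹ = 3.83 min

The south run ends above the east run because it starts faster; its working minutes, as read, are fewer.

In the north-east run, substrate is the limiting reagent. I borrow the forecast's partner exponent, scale the east early rate and keep the east working minutes:

early rate = 0.0191 M min⁻¹ × (1.20 M / 0.480 M)^0.8 = 0.0397 M min⁻¹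

target = 0.0397 M min⁻¹ × 4.07 min = 0.162 M, or 40.4% of the substrate

The forecast gives exponents of 0.8 for partner and 0.92 for substrate, and 34% for the north-east run, within 27% to 40%. Its ground is “The fall tracks time, not target”. My figure is higher than its figure, and I read mine as the high side: the count reads 3.83 min in the south run against 4.07 min in the east run, so it may shift with the charge.

    substrate + partner ⇌ target (0.1122 M⁻¹ min⁻¹, 0.07140 min⁻¹)
    2 partner → lost reagent (0.05898 M⁻¹ min⁻¹)
    2 substrate → homo dimer (0.04374 M⁻¹ min⁻¹)

The north-east run gives 34.4%. The partner exponent comes out at 1.1 and the substrate exponent at 1.1, both above the forecast's 0.8 and 0.92. Scaled with that partner exponent, the north-east early rate reckons to 0.0505 M min⁻¹; the north-east run made 0.138 M, so its count of working minutes is 2.73 min, against 4.07 min in the east run.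

The runs stem from a simulated flask with constants of no real substance.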